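**Retrosynthetic overview**

- The strategy rests on ring D. Its cis C3''=C4'' olefin lies between arene carbon C5' of ring B and the gem-dimethyl ether carbon C2'' on O4'. Ring D is therefore cut at that olefin by ring-closing metathesis, back to a C5' vinyl group and an O4' 1,1-dimethylallyl ether on a flavonol capped with four MOM groups. Ring D is closed last, and only MOM removal follows.
- Ring C comes from Algar–Flynn–Oyamada oxidative cyclisation of a 2'-hydroxychalcone, made by Claisen–Schmidt union of a ring A methyl ketone and a ring B aldehyde.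
- Ring A ketone: the C8 1,1-dimethylallyl group is set by aromatic Claisen rearrangement of the 4-O-prenyl ether of phloroacetophenone (equivalent ortho carbons, blocked para carbon), then regioselective bis-MOM protection. A prenyl ether on the chelated O2 is avoided because it tends to relay to the para carbon and give the linear C-prenyl isomer.
- Ring B aldehyde: from 3-bromo-4,5-dihydroxybenzaldehyde by O5-selective MOM protection through the dianion, Suzuki vinylation, then palladium-catalysed branched O-allylation. The cross-coupling comes before the tertiary allyl ether so that this ether never meets hot zerovalent palladium.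
- Order of ring formation: rings A and B are bought, ring C is formed in step 9, ring D in step 11.

Key step: step 11

Assumption: the target has no stereocentre and the ring D olefin is cis by ring constraint, so no stereocontrol is needed; the transient dihydroflavonol in the flavonol-forming step is racemic and is drawn as one enantiomer.

**Route**

Step 1
Reactants: 1 2,4,6-trihydroxyacetophenone; 2 1-bromo-3-methylbut-2-ene (prenyl bromide)
Product: 3 1-[2,6-dihydroxy-4-(3-methylbut-2-enyloxy)phenyl]ethanone
Conditions: K2CO3 (1.05 equiv), 2 (1.0 equiv), acetone, 25 to 40 °C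
Reagents that add atoms: none
Why: Williamson etherification in which the 4-OH, the only hydroxyl not hydrogen-bonded to the acetyl carbonyl and the most acidic one, should be alkylated in preference to O2/O6 and to ring carbon under one equivalent of weak base in a dry aprotic solvent.

Step 2
Reactants: 3 1-[2,6-dihydroxy-4-(3-methylbut-2-enyloxy)phenyl]ethanone
Product: 4 1-[2,4,6-trihydroxy-3-(2-methylbut-3-en-2-yl)phenyl]ethanone
Conditions: N,N-diethylaniline, 190 °C, argon
Reagents that add atoms: none
Why: Aromatic Claisen rearrangement ([3,3]-sigmatropic shift with allylic inversion) should deliver the 1,1-dimethylallyl group to C3, which is equivalent to C5 by symmetry, and tautomerisation restores the arene; the para carbon C1 carries the acetyl group, so a Cope relay to a linear C-prenyl isomer has no productive outlet, and the basic solvent suppresses acid-mediated cyclisation of the new olefin onto the neighbouring phenols.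

Step 3
Reactants: 4 1-[2,4,6-trihydroxy-3-(2-methylbut-3-en-2-yl)phenyl]ethanone
Product: 5 1-[2-hydroxy-4,6-bis(methoxymethoxy)-3-(2-methylbut-3-en-2-yl)phenyl]ethanone
Conditions: MOMCl (2.1 equiv), iPr2NEt (3 equiv), CH2Cl2, 0 °C to rt
Reagents that add atoms: chloromethyl methyl ether (MOMCl), COCCl
Why: O-alkylation to the methoxymethyl acetal, in which the unchelated 4-OH and the less hindered chelated 6-OH should react while the 2-OH, pressed by the tert-alkyl group into a strong hydrogen bond with the acetyl carbonyl, stays free as required for ring C.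

Step 4
Reactants: 6 3-bromo-4,5-dihydroxybenzaldehyde
Product: 8 3-bromo-4-hydroxy-5-(methoxymethoxy)benzaldehyde, via disodium catecholate dianion 7 (not isolated)
Conditions: NaH (2.2 equiv), DMF, 0 °C; MOMCl (1.0 equiv), 0 °C; then aq. NH4Cl
Reagents that add atoms: chloromethyl methyl ether (MOMCl), COCCl
Why: Regioselective mono-O-alkylation of a catechol dianion, in which the O4 phenoxide is delocalised into the para formyl group and flanked by bromine, so the more basic O5 phenoxide (meta to the aldehyde) should take the single equivalent of electrophile, the reverse of the selectivity seen with one equivalent of base.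

Step 5
Reactants: 8 3-bromo-4-hydroxy-5-(methoxymethoxy)benzaldehyde
Product: 9 4-hydroxy-3-(methoxymethoxy)-5-vinylbenzaldehyde
Conditions: vinylboronic acid pinacol ester (1.5 equiv), PdCl2(dppf) (3 mol %), K2CO3 (3 equiv), 1,4-dioxane/H2O 4:1, 85 °C; work-up at pH 5
Reagents that add atoms: 4,4,5,5-tetramethyl-2-vinyl-1,3,2-dioxaborolane, C=CB1OC(C)(C)C(C)(C)O1
Why: Suzuki–Miyaura cross-coupling, in which oxidative addition into the C–Br bond is helped by the para formyl group even with the phenol ionised and the MOM acetal tolerates aqueous carbonate; the coupling is placed before the tertiary allyl ether is made because hot zerovalent palladium would ionise that ether.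

Step 6
Reactants: 10 2-methylbut-3-en-2-ol
Product: 12 tert-butyl 2-methylbut-3-en-2-yl carbonate, via lithium 2-methylbut-3-en-2-olate 11 (not isolated)
Conditions: n-BuLi (1.05 equiv), THF, -78 to 0 °C; Boc2O (1.1 equiv), 0 °C to rt; then H2O
Reagents that add atoms: di-tert-butyl dicarbonate (Boc2O), CC(C)(C)OC(=O)OC(=O)OC(C)(C)C
Why: Alkoxycarbonylation of a tertiary lithium alkoxide by the dicarbonate, the usual way to a mixed tertiary allylic carbonate that serves as a 1,1-dimethylallyl donor.

Step 7
Reactants: 9 4-hydroxy-3-(methoxymethoxy)-5-vinylbenzaldehyde; 12 tert-butyl 2-methylbut-3-en-2-yl carbonate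
Product: 13 3-(methoxymethoxy)-4-[(2-methylbut-3-en-2-yl)oxy]-5-vinylbenzaldehyde
Conditions: 12 (2 equiv), Pd(PPh3)4 (2 mol %), THF, 0 °C, argon, stopped at full conversion of 9
Reagents that add atoms: none
Why: Tsuji–Trost O-allylation, in which zerovalent palladium ionises the tertiary carbonate to the 1,1-dimethyl-π-allyl complex with loss of CO2, the tert-butoxide set free deprotonates the acidic phenol, and the phenoxide should attack the more substituted allyl terminus under kinetic control to give the branched aryl ether, low temperature and low catalyst loading keeping it from re-ionising to the linear prenyl ether.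

Step 8
Reactants: 5 1-[2-hydroxy-4,6-bis(methoxymethoxy)-3-(2-methylbut-3-en-2-yl)phenyl]ethanone; 13 3-(methoxymethoxy)-4-[(2-methylbut-3-en-2-yl)oxy]-5-vinylbenzaldehyde
Product: 14 (E)-1-[2-hydroxy-4,6-bis(methoxymethoxy)-3-(2-methylbut-3-en-2-yl)phenyl]-3-{3-(methoxymethoxy)-4-[(2-methylbut-3-en-2-yl)oxy]-5-vinylphenyl}prop-2-en-1-one
Conditions: KOH (50% aq., excess), EtOH, rt
Reagents that add atoms: none
Why: Claisen–Schmidt (crossed aldol) condensation of a methyl ketone with a non-enolisable aldehyde, E1cB dehydration giving the E enone; the MOM acetals, the aryl tertiary allyl ether and the vinyl groups are inert to hydroxide at room temperature, and no later step exceeds 45 °C so the tertiary allyl ether is not exposed to sigmatropic rearrangement.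

Step 9
Reactants: 14 (E)-1-[2-hydroxy-4,6-bis(methoxymethoxy)-3-(2-methylbut-3-en-2-yl)phenyl]-3-{3-(methoxymethoxy)-4-[(2-methylbut-3-en-2-yl)oxy]-5-vinylphenyl}prop-2-en-1-one
Product: 16 3-hydroxy-5,7-bis(methoxymethoxy)-2-{3-(methoxymethoxy)-4-[(2-methylbut-3-en-2-yl)oxy]-5-vinylphenyl}-8-(2-methylbut-3-en-2-yl)-4H-chromen-4-one, via trans-dihydroflavonol 15 (not isolated)
Conditions: 30% aq. H2O2 (6 equiv), NaOH (2 M aq., 5 equiv), MeOH/THF, 0 °C to rt
Reagents that add atoms: hydrogen peroxide, OO
Why: Algar–Flynn–Oyamada reaction, in which hydroperoxide attacks the enone and the 2'-phenoxide closes ring C in the 6-endo sense at the benzylic carbon, a path that the para alkoxy group of ring B should favour over 5-exo closure to an aurone; the racemic trans-dihydroflavonol 15 is oxidised in the same flask so its two stereocentres vanish, and nucleophilic alkaline peroxide leaves the isolated vinyl groups alone.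

Step 10
Reactants: 16 3-hydroxy-5,7-bis(methoxymethoxy)-2-{3-(methoxymethoxy)-4-[(2-methylbut-3-en-2-yl)oxy]-5-vinylphenyl}-8-(2-methylbut-3-en-2-yl)-4H-chromen-4-one
Product: 17 3,5,7-tris(methoxymethoxy)-2-{3-(methoxymethoxy)-4-[(2-methylbut-3-en-2-yl)oxy]-5-vinylphenyl}-8-(2-methylbut-3-en-2-yl)-4H-chromen-4-one
Conditions: MOMCl (3 equiv), iPr2NEt (5 equiv), CH2Cl2, 0 °C to rt
Reagents that add atoms: chloromethyl methyl ether (MOMCl), COCCl
Why: O-alkylation of the acidic 3-OH to its MOM acetal, which removes the 3-hydroxy-4-keto chelating site before ruthenium is introduced.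

Step 11
Reactants: 17 3,5,7-tris(methoxymethoxy)-2-{3-(methoxymethoxy)-4-[(2-methylbut-3-en-2-yl)oxy]-5-vinylphenyl}-8-(2-methylbut-3-en-2-yl)-4H-chromen-4-one
Product: 18 3,5,7-tris(methoxymethoxy)-2-[8-(methoxymethoxy)-2,2-dimethyl-2H-chromen-6-yl]-8-(2-methylbut-3-en-2-yl)-4H-chromen-4-one (Broussonol A tetrakis-MOM ether)
Conditions: second-generation Grubbs catalyst RuCl2(=CHPh)(PCy3)(H2IMes) (5 mol %), CH2Cl2 (0.005 M), 40 °C, argon
Reagents that add atoms: none
Why: Olefin ring-closing metathesis: the ruthenium carbene should load first on the C5' styrene, the most accessible of the three terminal olefins, to give an ortho-alkoxy arylidene held beside O4', which adds across the vinyl group of the O4' 1,1-dimethylallyl ether in an intramolecular [2+2] step, and cycloreversion of the ruthenacyclobutane releases ethylene and forms the C3''=C4'' bond. The closest known reaction is the closure of 2-vinylaryl 1,1-dimethylallyl ethers to 2,2-dimethyl-2H-chromenes with the same class of catalyst. Ring D is closed as a six-membered ring from two exocyclic vinyl termini with the new olefin inside the ring, so its geometry can only be cis, and the gem-dimethyl group on C2'' favours the folded conformer. No stereocentre is created. The step needs chemoselectivity among three vinyl groups: the C8 1,1-dimethylallyl olefin sits on an all-carbon quaternary centre, has no partner within reach on ring A and is very slow in intermolecular metathesis, so at high dilution only the ring B pair should react, while the MOM group on O3 blocks the site that could chelate ruthenium and the 40 °C limit keeps the aryl tertiary allyl ether from sigmatropic rearrangement.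

Step 12
Reactants: 18 3,5,7-tris(methoxymethoxy)-2-[8-(methoxymethoxy)-2,2-dimethyl-2H-chromen-6-yl]-8-(2-methylbut-3-en-2-yl)-4H-chromen-4-one
Product: 19 Broussonol A, 3,5,7-trihydroxy-2-(8-hydroxy-2,2-dimethyl-2H-chromen-6-yl)-8-(2-methylbut-3-en-2-yl)-4H-chromen-4-one
Conditions: HCl (3 M aq.), MeOH/THF, 45 °C
Reagents that add atoms: none
Why: Acid-catalysed acetal exchange with methanol (MOM removal) should free the four hydroxyls as dimethoxymethane is formed, while the 2,2-dimethylchromene ether and the monosubstituted olefin of the C8 1,1-dimethylallyl group, which could protonate only to a secondary cation, should withstand dilute acid at this temperature.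

**Compound list**

1 | 2,4,6-trihydroxyacetophenone | CC(=O)c1c(O)cc(O)cc1O | starting material
2 | 1-bromo-3-methylbut-2-ene (prenyl bromide) | CC(C)=CCBr | starting material
3 | 1-[2,6-dihydroxy-4-(3-methylbut-2-enyloxy)phenyl]ethanone | CC(=O)c1c(O)cc(OCC=C(C)C)cc1O | intermediate
4 | 1-[2,4,6-trihydroxy-3-(2-methylbut-3-en-2-yl)phenyl]ethanone | CC(=O)c1c(O)cc(O)c(C(C)(C)C=C)c1O | intermediate
5 | 1-[2-hydroxy-4,6-bis(methoxymethoxy)-3-(2-methylbut-3-en-2-yl)phenyl]ethanone | CC(=O)c1c(O)c(C(C)(C)C=C)c(OCOC)cc1OCOC | intermediate
6 | 3-bromo-4,5-dihydroxybenzaldehyde | O=Cc1cc(O)c(O)c(Br)c1 | starting material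
7 | disodium 3-bromo-5-formylbenzene-1,2-diolate (formed in the flask, not isolated) | O=Cc1cc([O-])c([O-])c(Br)c1.[Na+].[Na+] | intermediate
8 | 3-bromo-4-hydroxy-5-(methoxymethoxy)benzaldehyde | O=Cc1cc(Br)c(O)c(OCOC)c1 | intermediate
9 | 4-hydroxy-3-(methoxymethoxy)-5-vinylbenzaldehyde | O=Cc1cc(C=C)c(O)c(OCOC)c1 | intermediate
10 | 2-methylbut-3-en-2-ol | CC(C)(O)C=C | starting material
11 | lithium 2-methylbut-3-en-2-olate (formed in the flask, not isolated) | [Li+].[O-]C(C)(C)C=C | intermediate
12 | tert-butyl 2-methylbut-3-en-2-yl carbonate | C=CC(C)(C)OC(=O)OC(C)(C)C | intermediate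
13 | 3-(methoxymethoxy)-4-[(2-methylbut-3-en-2-yl)oxy]-5-vinylbenzaldehyde | O=Cc1cc(C=C)c(OC(C)(C)C=C)c(OCOC)c1 | intermediate
14 | (E)-1-[2-hydroxy-4,6-bis(methoxymethoxy)-3-(2-methylbut-3-en-2-yl)phenyl]-3-{3-(methoxymethoxy)-4-[(2-methylbut-3-en-2-yl)oxy]-5-vinylphenyl}prop-2-en-1-one | C=CC(C)(C)c1c(O)c(C(=O)/C=C/c2cc(C=C)c(OC(C)(C)C=C)c(OCOC)c2)c(OCOC)cc1OCOC | intermediate
15 | trans-3-hydroxy-5,7-bis(methoxymethoxy)-2-{3-(methoxymethoxy)-4-[(2-methylbut-3-en-2-yl)oxy]-5-vinylphenyl}-8-(2-methylbut-3-en-2-yl)chroman-4-one (racemic, one enantiomer drawn; formed in the flask, not isolated) | C=Cc1cc(cc(OCOC)c1OC(C)(C)C=C)[C@@H]2[C@H](C(=O)c3c(OCOC)cc(OCOC)c(C(C)(C)C=C)c3O2)O | intermediate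
16 | 3-hydroxy-5,7-bis(methoxymethoxy)-2-{3-(methoxymethoxy)-4-[(2-methylbut-3-en-2-yl)oxy]-5-vinylphenyl}-8-(2-methylbut-3-en-2-yl)-4H-chromen-4-one | C=CC(C)(C)c1c(OCOC)cc(OCOC)c2c(=O)c(O)c(-c3cc(C=C)c(OC(C)(C)C=C)c(OCOC)c3)oc12 | intermediate
17 | 3,5,7-tris(methoxymethoxy)-2-{3-(methoxymethoxy)-4-[(2-methylbut-3-en-2-yl)oxy]-5-vinylphenyl}-8-(2-methylbut-3-en-2-yl)-4H-chromen-4-one (metathesis precursor) | C=CC(C)(C)c1c(OCOC)cc(OCOC)c2c(=O)c(OCOC)c(-c3cc(C=C)c(OC(C)(C)C=C)c(OCOC)c3)oc12 | intermediate
18 | 3,5,7-tris(methoxymethoxy)-2-[8-(methoxymethoxy)-2,2-dimethyl-2H-chromen-6-yl]-8-(2-methylbut-3-en-2-yl)-4H-chromen-4-one (Broussonol A tetrakis-MOM ether) | C=CC(C)(C)c1c(OCOC)cc(OCOC)c2c(=O)c(OCOC)c(-c3cc(OCOC)c4c(c3)C=CC(C)(C)O4)oc12 | intermediate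
19 | Broussonol A | C=CC(C)(C)c1c(O)cc(O)c2c(=O)c(O)c(-c3cc(O)c4c(c3)C=CC(C)(C)O4)oc12 | target

**Step count and risks**

Total step count: 12. Longest linear sequence: 8 steps (steps 1, 2, 3, 8, 9, 10, 11, 12 from 1; equally steps 4, 5, 7, 8, 9, 10, 11, 12 from 6).

Steps most likely to fail:

Step 9. The 6'-alkoxy group twists the enone out of the ring A plane, and ring closure may then run through the alpha carbon (five-membered, aurone-type closure) instead of the beta carbon, draining material from the flavonol path. The fallback separates ring closure from oxygenation. It sets out from 14: NaOAc in EtOH at 70 °C should close ring C by oxa-Michael addition to the racemic flavanone F1. Dehydrogenation with DDQ in 1,4-dioxane at 80 °C should give the flavone F2. C3 lithiation with LiN(iPr)2 in THF at -78 °C, trapping with B(OMe)3 and oxidation of the boronate with H2O2/NaOH at 0 °C should install the 3-hydroxyl. The sequence comes back to the route at 16.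

Step 7. The phenoxide is flanked by two ortho substituents and is a good leaving group, so attack at the primary allyl terminus, or re-ionisation of the branched ether by palladium followed by return to the linear isomer, may erode the branched selectivity on which the metathesis depends. The fallback builds the tertiary ether without a π-allyl intermediate. It sets out from 9: alkylation with 3-chloro-3-methylbut-1-yne, CuCl2·2H2O (catalytic) and DBU in MeCN at 0 °C should give the 1,1-dimethylpropargyl ether F3. Semi-hydrogenation with H2 over Pd on CaCO3 poisoned with Pb(OAc)2 (Lindlar catalyst) and quinoline in EtOAc, stopped after one equivalent of hydrogen, should give the 1,1-dimethylallyl ether. The sequence comes back to the route at 13.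

Step 11. On the polyoxygenated flavonol the catalyst may be held as an unreactive ortho-alkoxy arylidene chelate or bound by the carbonyl/acetal oxygens. Intermolecular metathesis at the styrene, or olefin migration by ruthenium hydrides, may then compete with ring closure. The fallback closes ring D before the flavone is built, on a small substrate with only two olefins. It sets out from 13: the same catalyst in CH2Cl2 at 40 °C should give the chromene aldehyde F4. Claisen–Schmidt condensation of F4 with 5 (KOH, EtOH, rt) should give the chromene chalcone F5. Alkaline H2O2 should give the chromene flavonol F6, and MOMCl/iPr2NEt then caps O3. The sequence comes back to the route at 18.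

**Further compounds**

F1 | step 9 | 5,7-bis(methoxymethoxy)-2-{3-(methoxymethoxy)-4-[(2-methylbut-3-en-2-yl)oxy]-5-vinylphenyl}-8-(2-methylbut-3-en-2-yl)chroman-4-one (racemic flavanone) | C=CC(C)(C)c1c(OCOC)cc(OCOC)c2c1OC(c1cc(C=C)c(OC(C)(C)C=C)c(OCOC)c1)CC2=O
F2 | step 9 | 5,7-bis(methoxymethoxy)-2-{3-(methoxymethoxy)-4-[(2-methylbut-3-en-2-yl)oxy]-5-vinylphenyl}-8-(2-methylbut-3-en-2-yl)-4H-chromen-4-one (flavone) | C=CC(C)(C)c1c(OCOC)cc(OCOC)c2c(=O)cc(-c3cc(C=C)c(OC(C)(C)C=C)c(OCOC)c3)oc12
F3 | step 7 | 3-(methoxymethoxy)-4-[(2-methylbut-3-yn-2-yl)oxy]-5-vinylbenzaldehyde | O=Cc1cc(C=C)c(OC(C)(C)C#C)c(OCOC)c1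
F4 | step 11 | 8-(methoxymethoxy)-2,2-dimethyl-2H-chromene-6-carbaldehyde | O=Cc1cc(OCOC)c2OC(C)(C)C=Cc2c1
F5 | step 11 | (E)-1-[2-hydroxy-4,6-bis(methoxymethoxy)-3-(2-methylbut-3-en-2-yl)phenyl]-3-[8-(methoxymethoxy)-2,2-dimethyl-2H-chromen-6-yl]prop-2-en-1-one | C=CC(C)(C)c1c(O)c(C(=O)/C=C/c2cc(OCOC)c3OC(C)(C)C=Cc3c2)c(OCOC)cc1OCOC
F6 | step 11 | 3-hydroxy-5,7-bis(methoxymethoxy)-2-[8-(methoxymethoxy)-2,2-dimethyl-2H-chromen-6-yl]-8-(2-methylbut-3-en-2-yl)-4H-chromen-4-one | C=CC(C)(C)c1c(OCOC)cc(OCOC)c2c(=O)c(O)c(-c3cc(OCOC)c4c(c3)C=CC(C)(C)O4)oc12
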